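The easy error with these runs is to take the columns read as the whole charge.

| flask | starting material | coupling partner | second substrate | protic impurity | remark | time |
|---|---|---|---|---|---|---|
| green | 0.15 M | 2 equiv (fed, over 30 min) | 2.5 equiv | 0.030 M | run made earlier; the fed solution adds 0.25 times the starting volume |  |
| red | 0.15 M | 2 equiv (fed, over 30 min) | 10 equiv | 0.030 M | run made earlier; the fed solution adds 0.25 times the starting volume |  |
| amber | 0.15 M | 2 equiv (fed, over 30 min) | 5 equiv | 0.045 M | run made earlier; the fed solution adds 0.25 times the starting volume |  |
| flask | 0.15 M | 2.00 equiv (fed, over 30 min) | 5.00 equiv | 0.0300 M | the fed solution adds 0.25 times the starting volume | 2.5 h |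

- green (time / h: target / %, starting material / %, over-reaction product / %): 0.250: 6.0, 87.5, 0.3; 0.333: 8.9, 83.3, 0.6; 0.500: 14.9, 75.0, 1.0; 0.833: 19.7, 66.8, 1.5; 1.33: 20.2, 62.3, 3.2; 2.00: 18.6, 59.3, 5.6; 3.00: 17.1, 56.4, 8.4
- red (time / h: target / %, starting material / %, over-reaction product / %): 0.250: 6.1, 87.8, 0.3; 0.333: 9.0, 84.3, 0.1; 0.500: 15.3, 75.3, 0.4; 0.833: 20.9, 66.9, 0.9; 1.33: 19.9, 62.4, 2.8; 2.00: 18.5, 60.5, 5.3; 3.00: 16.5, 57.4, 8.1
- amber (time / h: target / %, starting material / %, over-reaction product / %): 0.250: 6.2, 85.7, 0; 0.417: 11.9, 76.1, 0.2; 0.833: 18.6, 62.3, 1.0; 1.50: 18.6, 55.9, 3.8; 3.00: 15.3, 50.5, 7.5

(each reading ± 0.3 percentage points)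

- amounts are per litre of the starting volume; all of the dose is in the solution fed
- what was read earlier has a scatter of 0.3 percentage points, one standard deviation

- the species in which most of what was charged as starting material, at 2.5 h sits (target / over-reaction product / starting material)
- the largest share itself, whichever of these holds it, in percent of the starting material charged

Minutes of the meeting on the flask. The analyst reported that the columns fall short of the charge: at 3.00 h the gap was 18.1% in green, 18.0% in red and 26.7% in amber. The chair noted that green and red, with different second substrate, show nearly the same gap.

The process chemist proposed to count turnovers, supposing that each molecule of protic impurity takes one of starting material. That gives 20.0% for the flask, the same for green and red, and 30.0% for amber. She called this the impurity ceiling, the share of charged starting material that protic impurity can consume, the impurity being the limiting reagent of that loss. The gaps stood at 90.5% of the ceiling in green and 89.0% in amber. Green and amber differ in second substrate as well, so she argued from these two figures together with the chair's comparison of green and red that the gap follows the impurity.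

The analyst then averaged green and red at 2.00 h and 3.00 h, since the flask shares their impurity. This gave a gap of 17.1% and target plus over-reaction product of 24.5%. The meeting therefore committed to 58.4% starting material in the flask at 2.5 h. That figure is the mean of the starting-material readings at those two times, so it is no test of the ceiling.

The forecast says starting material at 58.1%, slightly below the meeting's figure, holding that “Second substrate therefore has essentially no effect on starting-material consumption”.

The flask gives starting material at 58.1%, with target at 17.6% and over-reaction product at 6.79%.

    starting material + coupling partner ⇌ target (K = 1.61 M⁻¹, k = 0.0889 M⁻¹ min⁻¹)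
    2 starting material → self-condensation product (k = 2.25 × 10⁻⁵ M⁻¹ min⁻¹)
    second substrate + coupling partner ⇌ second product (K = 0.360 M⁻¹, k = 7.48 × 10⁻⁴ M⁻¹ min⁻¹)
    coupling partner + target → over-reaction product (k = 0.0137 M⁻¹ min⁻¹)
    starting material + protic impurity → quenched substrate (k = 0.165 M⁻¹ min⁻¹)

In the flask, 13% of the impurity is left, so by this count it has taken 17.4% of the starting material charged, and quenched substrate stands at 17.5%. The neighbour flask with 8.00 equiv of coupling partner has the same ceiling, 20.0%. With 33% of its impurity left, the same count gives 13.4%, and its quenched substrate stands at 13.4%. That leaves 86.6% for the columns read and for self-condensation product, which stands at 0.0152%; the columns in that neighbour sum to 86.6%. There, starting material is down to 17.4% and target stands at 20.3%, while the largest share has moved to over-reaction product, at 48.9%.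

The earlier runs and the new flask are simulated for an exercise.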